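**Retrosynthetic overview**

1. Feature: in the middle flavan unit, C3 and C4 are adjacent carbons of ring C; C4 carries two aryl groups (its own ring A through C4a, and C6 of the bottom unit) and C3 carries only OH and H. Ring C is therefore opened at C3=C4 to a 1,1-diarylethene tied through O1–C2 to a vinyl group.
2. Endgame: hydrogenolysis of 14 benzyl ethers and one C–Br ⇐ hydroboration–oxidation of C3=C4 anti to the C2 aryl ⇐ ring-closing metathesis. Ring C of the middle unit is the only ring built.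
3. C2 of the middle unit: iridium-catalysed branched allylic etherification of a phenol with a cinnamyl carbonate made from caffeic acid.
4. 1,1-Diarylethene: aryllithium of the top–middle fragment plus 8-bromo-epicatechin-6-carbaldehyde, then oxidation and MeLi addition/dehydration.
5. Top–middle C4–C6 bond: 4α-arylation of C4-activated catechin with phloroglucinol, then para-silylation, ortho-iodination and benzylation; all other rings come intact from catechin and epicatechin.

Key step: step 20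

Assumption: the target is read as catechin-(4α→6)-catechin-(4α→6)-epicatechin (top and middle units 2,3-trans-3,4-trans, bottom unit 2,3-cis); slowly interconverting rotamers about the hindered aryl–C4 bonds are treated as one compound.

**Route**

Step 1
Reactants: 1 (+)-catechin
Product: 2 5,7,3',4'-tetra-O-benzylcatechin
Conditions: BnBr (4.4 equiv), K2CO3, DMF, 0 °C → rt
Reagents that add atoms: benzyl bromide BrCc1ccccc1
Why: Williamson etherification of the four phenols with carbonate base, which leaves the secondary 3-OH and both stereocentres untouched.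

Step 2
Reactants: 2 5,7,3',4'-tetra-O-benzylcatechin
Product: 3 3,5,7,3',4'-penta-O-benzylcatechin
Conditions: NaH, BnBr, n-Bu4NI (cat.), DMF, 0 °C → rt
Reagents that add atoms: benzyl bromide BrCc1ccccc1
Why: Williamson etherification of the 3-alkoxide; with all phenols capped no base-induced ring opening can epimerise C2.

Step 3
Reactants: 3 3,5,7,3',4'-penta-O-benzylcatechin
Product: 4 3,5,7,3',4'-penta-O-benzyl-4β-methoxycatechin (2R,3S,4S)
Conditions: DDQ, MeOH, CH2Cl2, rt
Reagents that add atoms: methanol CO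
Why: Oxidative C4 functionalisation of a flavan: DDQ abstracts hydride from the benzylic C4 activated by the ring A ethers and methanol traps the cation (4β expected; this configuration is lost again in step 4).

Step 4
Reactants: 4 3,5,7,3',4'-penta-O-benzyl-4β-methoxycatechin; 5 phloroglucinol
Product: 6 penta-O-benzylcatechin-(4α→2)-phloroglucinol
Conditions: phloroglucinol (5 equiv), BF3·OEt2 (0.3 equiv), THF/CH2Cl2, −20 → 0 °C
Reagents that add atoms: none
Why: Friedel–Crafts arylation of the flavan-4-yl cation (phloroglucinol capture); the symmetric nucleophile allows only one regioisomer and adds anti to the 3-benzyloxy group, setting C4 as 4α (3,4-trans).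

Step 5
Reactants: 6 penta-O-benzylcatechin-(4α→2)-phloroglucinol
Product: 7 mono-triisopropylsilyl ether of 6 at the phenol para to the flavanyl carbon
Conditions: i-Pr3SiCl (1.05 equiv), imidazole, DMF, 0 °C
Reagents that add atoms: triisopropylsilyl chloride CC(C)[Si](Cl)(C(C)C)C(C)C
Why: Sterically controlled silylation: the bulky chlorosilane reaches only the para phenol, which has two free ortho positions, while both ortho phenols are shielded by the flavan C4 substituent.

Step 6
Reactants: 7 para-silyl ether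
Product: 8 mono-iodide of 7 (iodine between the silyloxy group and one free phenol)
Conditions: I2 (1.0 equiv), NaHCO3, THF/H2O, 0 °C
Reagents that add atoms: iodine II
Why: Electrophilic aromatic iodination through the phenoxide, so that I2 attacks only the ring with free phenols, ortho to one OH and para to the other (the two open positions are equivalent), and leaves the all-ether rings alone.

Step 7
Reactants: 8 mono-iodide
Product: 9 4α-[2,6-bis(benzyloxy)-3-iodo-4-(triisopropylsilyloxy)phenyl]-penta-O-benzylcatechin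
Conditions: BnBr, K2CO3, n-Bu4NI (cat.), DMF, rt
Reagents that add atoms: benzyl bromide BrCc1ccccc1
Why: Williamson etherification of the two remaining phenols; the aryl triisopropylsilyl ether is stable to anhydrous carbonate.

Step 8
Reactants: 10 (−)-epicatechin
Product: 11 5,7,3',4'-tetra-O-benzylepicatechin
Conditions: BnBr (4.4 equiv), K2CO3, DMF, 0 °C → rt
Reagents that add atoms: benzyl bromide BrCc1ccccc1
Why: Williamson etherification of the four phenols, as in step 1.

Step 9
Reactants: 11 5,7,3',4'-tetra-O-benzylepicatechin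
Product: 12 3,5,7,3',4'-penta-O-benzylepicatechin
Conditions: NaH, BnBr, n-Bu4NI (cat.), DMF, 0 °C → rt
Reagents that add atoms: benzyl bromide BrCc1ccccc1
Why: Williamson etherification of the 3-alkoxide, as in step 2.

Step 10
Reactants: 12 3,5,7,3',4'-penta-O-benzylepicatechin
Product: 13 8-bromo-3,5,7,3',4'-penta-O-benzylepicatechin
Conditions: NBS (1.0 equiv), CH2Cl2, −78 °C → rt
Reagents that add atoms: N-bromosuccinimide O=C1CCC(=O)N1Br
Why: Electrophilic aromatic bromination, which in 5,7-dialkoxyflavans goes to C8 first; this blocks C8 and leaves C6 as the only free carbon of ring A.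

Step 11
Reactants: 13 8-bromo-penta-O-benzylepicatechin
Product: 15 8-bromo-3,5,7,3',4'-penta-O-benzylepicatechin-6-carbaldehyde, via C6 iminium salt 14 (not isolated)
Conditions: POCl3, DMF, ClCH2CH2Cl, 0 → 70 °C; then H2O, rt
Reagents that add atoms: N,N-dimethylformamide CN(C)C=O; water O
Why: Vilsmeier–Haack formylation: the chloroiminium ion attacks C6, the only open position of the trioxygenated ring A (the catechol-ether ring B is far less nucleophilic), and water hydrolyses the iminium salt to the aldehyde.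

Step 12
Reactants: 16 caffeic acid
Product: 17 benzyl (E)-3-[3,4-bis(benzyloxy)phenyl]acrylate
Conditions: BnBr (3.5 equiv), K2CO3, DMF, 60 °C
Reagents that add atoms: benzyl bromide BrCc1ccccc1
Why: Exhaustive benzylation (Williamson etherification of both phenols and alkylation of the carboxylate).

Step 13
Reactants: 17 benzyl (E)-3-[3,4-bis(benzyloxy)phenyl]acrylate
Product: 18 (E)-3-[3,4-bis(benzyloxy)phenyl]prop-2-en-1-ol
Conditions: i-Bu2AlH, CH2Cl2, −78 → 0 °C; aq. KNaC4H4O6
Reagents that add atoms: none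
Why: 1,2-Reduction of the cinnamate ester by the aluminium hydride gives the (E)-allylic alcohol without touching the alkene.

Step 14
Reactants: 18 (E)-3-[3,4-bis(benzyloxy)phenyl]prop-2-en-1-ol
Product: 19 (E)-3-[3,4-bis(benzyloxy)phenyl]allyl methyl carbonate
Conditions: ClCO2Me, pyridine, CH2Cl2, 0 °C
Reagents that add atoms: methyl chloroformate COC(=O)Cl
Why: O-Acylation of the allylic alcohol gives the carbonate that iridium ionises in step 19.

Step 15
Reactants: 9 aryl iodide of the top–middle fragment; 15 8-bromo-penta-O-benzylepicatechin-6-carbaldehyde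
Product: 21 diaryl carbinol (both carbinol epimers), via aryllithium 20 (not isolated)
Conditions: n-BuLi, THF, −78 °C; then 15, −78 → −30 °C; H2O
Reagents that add atoms: none
Why: Iodine–lithium exchange at −78 °C outruns any reaction of the benzyl ethers, and the aryllithium adds 1,2 to the aldehyde faster than it exchanges with the aryl bromide of 15; the new carbinol centre is removed in step 16.

Step 16
Reactants: 21 diaryl carbinol
Product: 22 diaryl ketone
Conditions: Dess–Martin periodinane, pyridine, CH2Cl2, 0 °C → rt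
Reagents that add atoms: none
Why: Dess–Martin oxidation of the secondary benzhydrol, buffered with pyridine so that the electron-rich carbinol does not ionise.

Step 17
Reactants: 22 diaryl ketone
Product: 24 1,1-diarylethene (triisopropylsilyl ether), via tertiary carbinol 23 (not isolated)
Conditions: MeLi, THF, −78 → −20 °C; H2O; then PPTS (cat.), 4 Å MS, CH2Cl2, rt
Reagents that add atoms: methyllithium [Li]C
Why: 1,2-Addition of the small nucleophile MeLi to the ketone, then acid-catalysed E1 dehydration of the tertiary diaryl carbinol, whose cation is stabilised by four ortho oxygen substituents and can only lose a methyl proton.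

Step 18
Reactants: 24 1,1-diarylethene (triisopropylsilyl ether)
Product: 25 2-(1-arylvinyl)phenol
Conditions: n-Bu4NF, THF, 0 °C; H2O
Reagents that add atoms: none
Why: Fluoride cleavage of the aryl silyl ether; benzyl ethers, the aryl bromide and the diarylethene are inert to fluoride.

Step 19
Reactants: 25 2-(1-arylvinyl)phenol; 19 (E)-3-[3,4-bis(benzyloxy)phenyl]allyl methyl carbonate
Product: 27 aryl (S)-1-[3,4-bis(benzyloxy)phenyl]allyl ether, via lithium phenoxide 26 (not isolated)
Conditions: LiN(SiMe3)2, THF, 0 °C; then 19 (1.5 equiv), [Ir(cod)Cl]2 (4 mol %), (Sa,Sc,Sc)-(1,1'-binaphthalene-2,2'-diyl) N,N-bis(1-phenylethyl)phosphoramidite (8 mol %), THF, rt; H2O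
Reagents that add atoms: none
Why: Iridium-catalysed asymmetric allylic etherification: the phenoxide attacks the substituted terminus of the allyliridium intermediate anti to the metal, and this ligand antipode is expected, by the usual sense of induction for cinnamyl carbonates with O-nucleophiles, to fix the new centre as S (it becomes 2R of the middle unit once C3 carries oxygen), the catalyst overriding the remote stereocentres.

Step 20
Reactants: 27 aryl (S)-1-arylallyl ether with the ortho 1-(8-bromo-epicatechin-6-yl)vinyl group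
Product: 28 tetradeca-O-benzyl-8-bromo trimer with the middle unit as a (2S)-4-aryl-2H-chromene
Conditions: second-generation Grubbs catalyst (H2IMes)(PCy3)Cl2Ru=CHPh (10 mol %, two portions), degassed toluene, 80 °C, Ar sparge, dark
Reagents that add atoms: none
Why: The ruthenium benzylidene first exchanges onto the unhindered monosubstituted vinyl group of the 1-arylallyl ether; the alkylidene now on C3 adds to the ortho 1,1-diarylethene through a ruthenacyclobutane that cycloreverts to the C3=C4 bond and a ruthenium methylidene, and ethylene leaves. The closest known reaction type is ring-closing metathesis of 2-(1-arylvinyl)aryl allyl ethers to 4-aryl-2H-chromenes with this catalyst. Ring C of the middle unit (O1, C2, C3, C4, C4a, C8a) closes in the six-membered mode, a monosubstituted and a 1,1-disubstituted alkene being merged into one endocyclic trisubstituted alkene. No stereocentre is formed, and the C2 centre from step 19 is kept as long as the allylic C2–O bond does not ionise and the chromene does not ring-open photochemically, hence acid-free toluene and exclusion of light. The step needs initiation at the vinyl group and not at the diarylethene, which the substrate secures because the 1,1-diarylethene flanked by four ortho oxygen substituents can neither load ruthenium first nor homodimerise, so its only productive reaction is the intramolecular one. Removal of ethylene by the argon stream at 80 °C makes the closure irreversible.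

Step 21
Reactants: 28 trimer with the middle 4-aryl-2H-chromene
Product: 30 tetradeca-O-benzyl-8-bromo-catechin-(4α→6)-catechin-(4α→6)-epicatechin with free middle 3-OH, via C3 alkylborane 29 (not isolated)
Conditions: BH3·SMe2, THF, 0 °C → rt; then H2O2, aq. NaOH, 0 °C → rt
Reagents that add atoms: hydrogen peroxide OO
Why: Hydroboration–oxidation of a flav-3-ene: H–B adds syn across C3=C4 from the face opposite the C2 aryl, boron going to the non-benzylic C3 and hydrogen to the doubly benzylic C4, and oxidation with retention gives the 3β-OH, 4α-aryl (2,3-trans-3,4-trans) middle unit.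

Step 22
Reactants: 30 protected trimer
Product: 31 catechin-(4α→6)-catechin-(4α→6)-epicatechin (CNP0163146.3)
Conditions: H2 (1 atm), Pd(OH)2 on carbon, Et3N, THF/MeOH/H2O, rt
Reagents that add atoms: none

Why: Hydrogenolysis cleaves all fourteen benzyl ethers and the aryl C–Br bond in one operation, with Et3N taking up the HBr so that the acid-labile interflavan bonds survive.

**Compound list**

1 | (+)-catechin | O[C@H]1Cc2c(O)cc(O)cc2O[C@@H]1c1ccc(O)c(O)c1 | starting material
2 | 5,7,3',4'-tetra-O-benzylcatechin | O[C@H]1Cc2c(OCc9ccccc9)cc(OCc9ccccc9)cc2O[C@@H]1c7ccc(OCc9ccccc9)c(OCc9ccccc9)c7 | intermediate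
3 | 3,5,7,3',4'-penta-O-benzylcatechin | c9ccccc9COc1cc(OCc9ccccc9)c2c(c1)O[C@H](c7ccc(OCc9ccccc9)c(OCc9ccccc9)c7)[C@@H](OCc9ccccc9)C2 | intermediate
4 | 3,5,7,3',4'-penta-O-benzyl-4β-methoxycatechin | c9ccccc9COc1cc(OCc9ccccc9)c2c(c1)O[C@H](c7ccc(OCc9ccccc9)c(OCc9ccccc9)c7)[C@@H](OCc9ccccc9)[C@H]2OC | intermediate
5 | phloroglucinol | Oc1cc(O)cc(O)c1 | starting material
6 | penta-O-benzylcatechin-(4α→2)-phloroglucinol | c9ccccc9COc1cc(OCc9ccccc9)c2c(c1)O[C@H](c7ccc(OCc9ccccc9)c(OCc9ccccc9)c7)[C@@H](OCc9ccccc9)[C@@H]2c1c(O)cc(O)cc1O | intermediate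
7 | para-O-triisopropylsilyl ether of 6 | c9ccccc9COc1cc(OCc9ccccc9)c2c(c1)O[C@H](c7ccc(OCc9ccccc9)c(OCc9ccccc9)c7)[C@@H](OCc9ccccc9)[C@@H]2c1c(O)cc(O[Si](C(C)C)(C(C)C)C(C)C)cc1O | intermediate
8 | mono-iodide of 7 | c9ccccc9COc1cc(OCc9ccccc9)c2c(c1)O[C@H](c7ccc(OCc9ccccc9)c(OCc9ccccc9)c7)[C@@H](OCc9ccccc9)[C@@H]2c1c(O)cc(O[Si](C(C)C)(C(C)C)C(C)C)c(I)c1O | intermediate
9 | 4α-[2,6-bis(benzyloxy)-3-iodo-4-(triisopropylsilyloxy)phenyl]-penta-O-benzylcatechin | c9ccccc9COc1cc(OCc9ccccc9)c2c(c1)O[C@H](c7ccc(OCc9ccccc9)c(OCc9ccccc9)c7)[C@@H](OCc9ccccc9)[C@@H]2c1c(OCc9ccccc9)cc(O[Si](C(C)C)(C(C)C)C(C)C)c(I)c1OCc9ccccc9 | intermediate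
10 | (−)-epicatechin | O[C@@H]1Cc2c(O)cc(O)cc2O[C@@H]1c1ccc(O)c(O)c1 | starting material
11 | 5,7,3',4'-tetra-O-benzylepicatechin | O[C@@H]1Cc2c(OCc9ccccc9)cc(OCc9ccccc9)cc2O[C@@H]1c7ccc(OCc9ccccc9)c(OCc9ccccc9)c7 | intermediate
12 | 3,5,7,3',4'-penta-O-benzylepicatechin | c9ccccc9CO[C@@H]1Cc2c(OCc9ccccc9)cc(OCc9ccccc9)cc2O[C@@H]1c7ccc(OCc9ccccc9)c(OCc9ccccc9)c7 | intermediate
13 | 8-bromo-3,5,7,3',4'-penta-O-benzylepicatechin | c9ccccc9CO[C@@H]1Cc2c(OCc9ccccc9)cc(OCc9ccccc9)c(Br)c2O[C@@H]1c7ccc(OCc9ccccc9)c(OCc9ccccc9)c7 | intermediate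
14 | C6 N,N-dimethyliminium dichlorophosphate of 13 | c9ccccc9CO[C@@H]1Cc2c(OCc9ccccc9)c(C=[N+](C)C)c(OCc9ccccc9)c(Br)c2O[C@@H]1c7ccc(OCc9ccccc9)c(OCc9ccccc9)c7.[O-]P(=O)(Cl)Cl | intermediate (not isolated)
15 | 8-bromo-3,5,7,3',4'-penta-O-benzylepicatechin-6-carbaldehyde | c9ccccc9CO[C@@H]1Cc2c(OCc9ccccc9)c(C=O)c(OCc9ccccc9)c(Br)c2O[C@@H]1c7ccc(OCc9ccccc9)c(OCc9ccccc9)c7 | intermediate
16 | caffeic acid | OC(=O)/C=C/c1ccc(O)c(O)c1 | starting material
17 | benzyl (E)-3-[3,4-bis(benzyloxy)phenyl]acrylate | O=C(OCc9ccccc9)/C=C/c7ccc(OCc9ccccc9)c(OCc9ccccc9)c7 | intermediate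
18 | (E)-3-[3,4-bis(benzyloxy)phenyl]prop-2-en-1-ol | OC/C=C/c7ccc(OCc9ccccc9)c(OCc9ccccc9)c7 | intermediate
19 | (E)-3-[3,4-bis(benzyloxy)phenyl]allyl methyl carbonate | COC(=O)OC/C=C/c7ccc(OCc9ccccc9)c(OCc9ccccc9)c7 | intermediate
20 | aryllithium from 9 (Li in place of I) | c9ccccc9COc1cc(OCc9ccccc9)c2c(c1)O[C@H](c7ccc(OCc9ccccc9)c(OCc9ccccc9)c7)[C@@H](OCc9ccccc9)[C@@H]2c1c(OCc9ccccc9)cc(O[Si](C(C)C)(C(C)C)C(C)C)c([Li])c1OCc9ccccc9 | intermediate (not isolated)
21 | diaryl carbinol (epimers at the carbinol carbon) | c9ccccc9COc1cc(OCc9ccccc9)c2c(c1)O[C@H](c7ccc(OCc9ccccc9)c(OCc9ccccc9)c7)[C@@H](OCc9ccccc9)[C@@H]2c1c(OCc9ccccc9)cc(O[Si](C(C)C)(C(C)C)C(C)C)c(c1OCc9ccccc9)C(O)c1c(OCc9ccccc9)c(Br)c3c(c1OCc9ccccc9)C[C@@H](OCc9ccccc9)[C@@H](c7ccc(OCc9ccccc9)c(OCc9ccccc9)c7)O3 | intermediate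
22 | diaryl ketone | c9ccccc9COc1cc(OCc9ccccc9)c2c(c1)O[C@H](c7ccc(OCc9ccccc9)c(OCc9ccccc9)c7)[C@@H](OCc9ccccc9)[C@@H]2c1c(OCc9ccccc9)cc(O[Si](C(C)C)(C(C)C)C(C)C)c(c1OCc9ccccc9)C(=O)c1c(OCc9ccccc9)c(Br)c3c(c1OCc9ccccc9)C[C@@H](OCc9ccccc9)[C@@H](c7ccc(OCc9ccccc9)c(OCc9ccccc9)c7)O3 | intermediate
23 | tertiary 1,1-diarylethanol | c9ccccc9COc1cc(OCc9ccccc9)c2c(c1)O[C@H](c7ccc(OCc9ccccc9)c(OCc9ccccc9)c7)[C@@H](OCc9ccccc9)[C@@H]2c1c(OCc9ccccc9)cc(O[Si](C(C)C)(C(C)C)C(C)C)c(c1OCc9ccccc9)C(C)(O)c1c(OCc9ccccc9)c(Br)c3c(c1OCc9ccccc9)C[C@@H](OCc9ccccc9)[C@@H](c7ccc(OCc9ccccc9)c(OCc9ccccc9)c7)O3 | intermediate (not isolated)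
24 | 1,1-diarylethene, triisopropylsilyl ether | c9ccccc9COc1cc(OCc9ccccc9)c2c(c1)O[C@H](c7ccc(OCc9ccccc9)c(OCc9ccccc9)c7)[C@@H](OCc9ccccc9)[C@@H]2c1c(OCc9ccccc9)cc(O[Si](C(C)C)(C(C)C)C(C)C)c(c1OCc9ccccc9)C(=C)c1c(OCc9ccccc9)c(Br)c3c(c1OCc9ccccc9)C[C@@H](OCc9ccccc9)[C@@H](c7ccc(OCc9ccccc9)c(OCc9ccccc9)c7)O3 | intermediate
25 | 2-(1-arylvinyl)phenol | c9ccccc9COc1cc(OCc9ccccc9)c2c(c1)O[C@H](c7ccc(OCc9ccccc9)c(OCc9ccccc9)c7)[C@@H](OCc9ccccc9)[C@@H]2c1c(OCc9ccccc9)cc(O)c(c1OCc9ccccc9)C(=C)c1c(OCc9ccccc9)c(Br)c3c(c1OCc9ccccc9)C[C@@H](OCc9ccccc9)[C@@H](c7ccc(OCc9ccccc9)c(OCc9ccccc9)c7)O3 | intermediate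
26 | lithium phenoxide of 25 | c9ccccc9COc1cc(OCc9ccccc9)c2c(c1)O[C@H](c7ccc(OCc9ccccc9)c(OCc9ccccc9)c7)[C@@H](OCc9ccccc9)[C@@H]2c1c(OCc9ccccc9)cc([O-])c(c1OCc9ccccc9)C(=C)c1c(OCc9ccccc9)c(Br)c3c(c1OCc9ccccc9)C[C@@H](OCc9ccccc9)[C@@H](c7ccc(OCc9ccccc9)c(OCc9ccccc9)c7)O3.[Li+] | intermediate (not isolated)
27 | aryl (S)-1-[3,4-bis(benzyloxy)phenyl]allyl ether (metathesis precursor) | c9ccccc9COc1cc(OCc9ccccc9)c2c(c1)O[C@H](c7ccc(OCc9ccccc9)c(OCc9ccccc9)c7)[C@@H](OCc9ccccc9)[C@@H]2c1c(OCc9ccccc9)cc(O[C@H](c7ccc(OCc9ccccc9)c(OCc9ccccc9)c7)C=C)c(c1OCc9ccccc9)C(=C)c1c(OCc9ccccc9)c(Br)c3c(c1OCc9ccccc9)C[C@@H](OCc9ccccc9)[C@@H](c7ccc(OCc9ccccc9)c(OCc9ccccc9)c7)O3 | intermediate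
28 | trimer with the middle unit as (2S)-4-aryl-2H-chromene | c9ccccc9COc1cc(OCc9ccccc9)c2c(c1)O[C@H](c7ccc(OCc9ccccc9)c(OCc9ccccc9)c7)[C@@H](OCc9ccccc9)[C@@H]2c1c(OCc9ccccc9)cc2c(c1OCc9ccccc9)C(c1c(OCc9ccccc9)c(Br)c3c(c1OCc9ccccc9)C[C@@H](OCc9ccccc9)[C@@H](c7ccc(OCc9ccccc9)c(OCc9ccccc9)c7)O3)=C[C@@H](c7ccc(OCc9ccccc9)c(OCc9ccccc9)c7)O2 | intermediate
29 | C3 alkylborane of the middle unit | c9ccccc9COc1cc(OCc9ccccc9)c2c(c1)O[C@H](c7ccc(OCc9ccccc9)c(OCc9ccccc9)c7)[C@@H](OCc9ccccc9)[C@@H]2c1c(OCc9ccccc9)cc2c(c1OCc9ccccc9)[C@@H](c1c(OCc9ccccc9)c(Br)c3c(c1OCc9ccccc9)C[C@@H](OCc9ccccc9)[C@@H](c7ccc(OCc9ccccc9)c(OCc9ccccc9)c7)O3)[C@H](B)[C@@H](c7ccc(OCc9ccccc9)c(OCc9ccccc9)c7)O2 | intermediate (not isolated)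
30 | tetradeca-O-benzyl-8-bromo-catechin-(4α→6)-catechin-(4α→6)-epicatechin, middle 3-OH free | c9ccccc9COc1cc(OCc9ccccc9)c2c(c1)O[C@H](c7ccc(OCc9ccccc9)c(OCc9ccccc9)c7)[C@@H](OCc9ccccc9)[C@@H]2c1c(OCc9ccccc9)cc2c(c1OCc9ccccc9)[C@@H](c1c(OCc9ccccc9)c(Br)c3c(c1OCc9ccccc9)C[C@@H](OCc9ccccc9)[C@@H](c7ccc(OCc9ccccc9)c(OCc9ccccc9)c7)O3)[C@H](O)[C@@H](c7ccc(OCc9ccccc9)c(OCc9ccccc9)c7)O2 | intermediate
31 | catechin-(4α→6)-catechin-(4α→6)-epicatechin (CNP0163146.3) | Oc1cc(O)c2c(c1)O[C@H](c1ccc(O)c(O)c1)[C@@H](O)[C@@H]2c1c(O)cc2c(c1O)[C@@H](c1c(O)cc3c(c1O)C[C@@H](O)[C@@H](c1ccc(O)c(O)c1)O3)[C@H](O)[C@@H](c1ccc(O)c(O)c1)O2 | target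

**Step count**

Total step count: 22. Longest linear sequence: 15 steps (steps 1–7, then 15–22).

**Steps most likely to fail**

Step 20 (ring-closing metathesis). The ruthenium alkylidene formed at the vinyl group may fail to add to the shielded 1,1-diarylethene, so that catalyst decay, alkene isomerisation and loss of the allyl group overtake ring closure. The fallback replaces the reluctant alkene by a carbonyl group (olefin metathesis followed by intramolecular carbonyl olefination with a stoichiometric molybdenum alkylidene). It sets out from ketone 22. n-Bu4NF removes the silyl group to give the hydroxy ketone F1. LiN(SiMe3)2 converts it into the lithium phenoxide F2, which is etherified with carbonate 19 under the iridium conditions of step 19 to the keto allyl ether F3. One equivalent of Mo(=CHCMe2Ph)(=N-2,6-i-Pr2C6H3)[OCMe(CF3)2]2 in benzene at rt then exchanges onto the vinyl group, and the new alkylidene on C3 olefinates the diaryl ketone in a Wittig-like, irreversible step that forms C3=C4. The fallback returns to the route at 28.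

Step 19 (iridium-catalysed etherification). Attack of the bulky ortho-substituted phenoxide on the allyliridium intermediate may be slow, so that the branched ether re-ionises and drifts to the linear cinnamyl ether or to a mixture of C2 epimers. The fallback is a Mitsunobu etherification with inversion, starting from phenol 25. The partner is (R)-1-[3,4-bis(benzyloxy)phenyl]prop-2-en-1-ol F4, made in one step from commercial 3,4-bis(benzyloxy)benzaldehyde by amino-alcohol-catalysed enantioselective addition of Zn(CH=CH2)2. PPh3 and diisopropyl azodicarboxylate in toluene at −20 °C should give the (S)-ether with inversion at the carbinol carbon. Any C2 epimer or linear ether from competing ionisation is a diastereomer or constitutional isomer and would be removed by chromatography. The fallback returns to the route at 27.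

Step 17 (methyl addition and dehydration). MeLi may fail to reach a carbonyl carbon flanked by four ortho oxygen substituents, or bromine–lithium exchange at C8 of the bottom unit may compete; the tertiary cation formed on dehydration could also be trapped instead of losing a proton. The fallback is a titanium carbenoid olefination that passes through no cation. It sets out from ketone 22: Cp2TiMe2 in toluene at 70 °C in the dark transfers CH2 to the carbonyl group through an oxatitanacyclobutane. This fallback makes no new compound (F0) and returns to the route at 24.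

**Further compounds**

F1 | step 20 | hydroxy ketone (22 without the silyl group) | c9ccccc9COc1cc(OCc9ccccc9)c2c(c1)O[C@H](c7ccc(OCc9ccccc9)c(OCc9ccccc9)c7)[C@@H](OCc9ccccc9)[C@@H]2c1c(OCc9ccccc9)cc(O)c(c1OCc9ccccc9)C(=O)c1c(OCc9ccccc9)c(Br)c3c(c1OCc9ccccc9)C[C@@H](OCc9ccccc9)[C@@H](c7ccc(OCc9ccccc9)c(OCc9ccccc9)c7)O3
F2 | step 20 | lithium phenoxide of F1 | c9ccccc9COc1cc(OCc9ccccc9)c2c(c1)O[C@H](c7ccc(OCc9ccccc9)c(OCc9ccccc9)c7)[C@@H](OCc9ccccc9)[C@@H]2c1c(OCc9ccccc9)cc([O-])c(c1OCc9ccccc9)C(=O)c1c(OCc9ccccc9)c(Br)c3c(c1OCc9ccccc9)C[C@@H](OCc9ccccc9)[C@@H](c7ccc(OCc9ccccc9)c(OCc9ccccc9)c7)O3.[Li+]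
F3 | step 20 | keto (S)-1-arylallyl ether | c9ccccc9COc1cc(OCc9ccccc9)c2c(c1)O[C@H](c7ccc(OCc9ccccc9)c(OCc9ccccc9)c7)[C@@H](OCc9ccccc9)[C@@H]2c1c(OCc9ccccc9)cc(O[C@H](c7ccc(OCc9ccccc9)c(OCc9ccccc9)c7)C=C)c(c1OCc9ccccc9)C(=O)c1c(OCc9ccccc9)c(Br)c3c(c1OCc9ccccc9)C[C@@H](OCc9ccccc9)[C@@H](c7ccc(OCc9ccccc9)c(OCc9ccccc9)c7)O3
F4 | step 19 | (R)-1-[3,4-bis(benzyloxy)phenyl]prop-2-en-1-ol | O[C@@H](c7ccc(OCc9ccccc9)c(OCc9ccccc9)c7)C=C
F0 | step 17 | none | none
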